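**Strategy**

Ring C is opened at two bonds that both end on ring A: the aryl ether bond O1–C8a and the ketone–aryl bond C4–C4a. One operation makes both by inserting 3,4,5-trimethoxybenzyne between the carbinol oxygen and the amide carbonyl of an acyclic anti-aldol unit: fluoride unmasks the alkoxide, which adds to the aryne, and the aryl anion then closes onto a Weinreb amide. The step exploits the ortho relation of O1 and the C4 carbonyl on ring A and the oxygen at C5 beside C4a, which directs the addition. The precursor is an O-silylated (2R,3R)-3-aryl-3-hydroxy-2-methoxypropanamide that already holds C2 and C3; BCl3 finally frees the three phenols.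

Key step: step 9

Remark: flavanone numbering is used for the target (O1, C2, C3, C4, C4a, C5 to C8, C8a; ring A is the benzo ring, ring B the 2-aryl ring, ring C the pyranone ring).

Assumption: the anti-glycolate aldol of step 4 is taken to follow the chelated-enolate, open-transition-state model, so that the (S)-auxiliary gives the (2R,3R) adduct; if the facial sense proved opposite, the (R)-auxiliary would be used and nothing else changes.

**Route**

Step 1
Reactants: 1 2-methoxybenzene-1,4-diol (methoxyhydroquinone)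
Product: 2 1,4-bis(benzyloxy)-2-methoxybenzene
Conditions: BnBr, K2CO3, DMF, rt to 60 °C, under N2
Reagents that add atoms: benzyl bromide BrCc1ccccc1
Why: Williamson etherification of both phenols under mild base should be clean, and working under nitrogen keeps the hydroquinone from oxidising before it is capped.

Step 2
Reactants: 2 1,4-bis(benzyloxy)-2-methoxybenzene
Product: 4 2,5-bis(benzyloxy)-4-methoxybenzaldehyde, via iminium salt 3 (not isolated)
Conditions: POCl3, DMF, 0 to 70 °C; then H2O
Reagents that add atoms: N,N-dimethylformamide CN(C)C=O; water O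
Why: Vilsmeier–Haack formylation should go to the one position that is para to the methoxy group and ortho to a benzyloxy group, the same preference that turns 1,2,4-trimethoxybenzene into 2,4,5-trimethoxybenzaldehyde, and iminium salt 3 is hydrolysed on work-up.

Step 3
Reactants: 5 (S)-4-benzyl-1,3-oxazolidine-2-thione; 6 methoxyacetyl chloride
Product: 7 (S)-4-benzyl-3-(methoxyacetyl)-1,3-oxazolidine-2-thione
Conditions: Et3N, CH2Cl2, 0 °C
Reagents that add atoms: none
Why: N-acylation of the oxazolidinethione with an acid chloride and a tertiary amine is the standard way to load this auxiliary.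

Step 4
Reactants: 7 (S)-4-benzyl-3-(methoxyacetyl)-1,3-oxazolidine-2-thione; 4 2,5-bis(benzyloxy)-4-methoxybenzaldehyde
Product: 10 (4S)-4-benzyl-3-[(2R,3R)-3-[2,5-bis(benzyloxy)-4-methoxyphenyl]-3-hydroxy-2-methoxypropanoyl]-1,3-oxazolidine-2-thione, via titanium enolate 8 (not isolated), via titanium aldolate 9 (not isolated)
Conditions: 7, TiCl4, i-Pr2NEt, CH2Cl2, −78 °C; then 4 premixed with TiCl4, −78 °C; then H2O
Reagents that add atoms: none
Why: anti-selective titanium glycolate aldol reaction of an N-glycolyloxazolidinethione (Crimmins type), in which the chelated (Z)-enolate 8 is attacked on the face away from the benzyl group, setting the methoxy-bearing carbon as R, and the TiCl4-bound aldehyde reacts through an open transition state, setting the carbinol carbon as R in the anti relationship.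

Step 5
Reactants: 10 (4S)-4-benzyl-3-[(2R,3R)-3-[2,5-bis(benzyloxy)-4-methoxyphenyl]-3-hydroxy-2-methoxypropanoyl]-1,3-oxazolidine-2-thione
Product: 11 (2R,3R)-3-[2,5-bis(benzyloxy)-4-methoxyphenyl]-3-hydroxy-N,2-dimethoxy-N-methylpropanamide
Conditions: MeNHOMe·HCl, imidazole, CH2Cl2, rt
Reagents that add atoms: N,O-dimethylhydroxylamine hydrochloride CNOC.Cl
Why: the N-acyloxazolidinethione is an activated amide that N,O-dimethylhydroxylamine should displace directly under imidazole buffering without touching the free hydroxyl or either stereocentre, and auxiliary 5 is recovered.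

Step 6
Reactants: 11 (2R,3R)-3-[2,5-bis(benzyloxy)-4-methoxyphenyl]-3-hydroxy-N,2-dimethoxy-N-methylpropanamide
Product: 12 (2R,3R)-3-[2,5-bis(benzyloxy)-4-methoxyphenyl]-N,2-dimethoxy-N-methyl-3-[(trimethylsilyl)oxy]propanamide
Conditions: TMSCl, imidazole, CH2Cl2, 0 °C
Reagents that add atoms: chlorotrimethylsilane C[Si](C)(C)Cl
Why: silylation of the secondary benzylic alcohol removes the only acidic proton of the substrate and turns the hydroxyl into a fluoride-labile alkoxide precursor.

Step 7
Reactants: 13 3,4,5-trimethoxyphenol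
Product: 14 2-bromo-3,4,5-trimethoxyphenol
Conditions: NBS (1.0 equiv), CH2Cl2, −78 to 0 °C
Reagents that add atoms: N-bromosuccinimide O=C1CCC(=O)N1Br
Why: electrophilic bromination should go ortho to the hydroxyl because the para position carries a methoxy group, and one equivalent of NBS at low temperature should stop at the monobromide.

Step 8
Reactants: 14 2-bromo-3,4,5-trimethoxyphenol
Product: 18 3,4,5-trimethoxy-2-(trimethylsilyl)phenyl trifluoromethanesulfonate, via aryl silyl ether 15 (not isolated), via aryllithium 16 (not isolated), via lithium phenolate 17 (not isolated)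
Conditions: HMDS, THF, 65 °C, then evaporation; n-BuLi, THF, −78 °C; Tf2O, −78 °C to rt
Reagents that add atoms: hexamethyldisilazane C[Si](C)(C)N[Si](C)(C)C; trifluoromethanesulfonic anhydride O=S(=O)(OS(=O)(=O)C(F)(F)F)C(F)(F)F
Why: one-flask O-silylation, bromine–lithium exchange, retro-Brook 1,3-shift of silicon from oxygen to carbon and O-triflation of the phenolate is the standard route to ortho-silylaryl triflates (Kobayashi aryne precursors).

Step 9
Reactants: 12 (2R,3R)-3-[2,5-bis(benzyloxy)-4-methoxyphenyl]-N,2-dimethoxy-N-methyl-3-[(trimethylsilyl)oxy]propanamide; 18 3,4,5-trimethoxy-2-(trimethylsilyl)phenyl trifluoromethanesulfonate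
Product: 23 (2R,3R)-2-[2,5-bis(benzyloxy)-4-methoxyphenyl]-3,5,6,7-tetramethoxy-2,3-dihydro-4H-chromen-4-one, via 3,4,5-trimethoxybenzyne 19 (not isolated), via potassium alkoxide 20 (not isolated), via aryl potassium 21 (not isolated), via potassium hemiaminalate 22 (not isolated)
Conditions: KF, 18-crown-6, DME, 0 °C to rt, 18 (1.5 equiv) added slowly; then aq. NH4Cl
Reagents that add atoms: none
Why: Proposed new method: fluoride removes both silyl groups, giving potassium alkoxide 20 and, by loss of triflate, aryne 19; the alkoxide oxygen adds to the aryne carbon remote from the flanking methoxy group (bond O1–C8a), and the aryl anion 21 so placed next to that methoxy group attacks the Weinreb amide carbonyl (bond C4–C4a) to give tetrahedral adduct 22, which should persist until the quench releases the ketone. The closest known reaction type is the fluoride-induced annulation of arynes with salicylate esters to xanthones (O-arylation followed by intramolecular acyl substitution), supported by the known O–H insertion of arynes into aliphatic alcohols and aryne insertion into amide bonds; its use on an aliphatic β-silyloxy amide to build a chroman-4-one is not established. Ring C closes by 6-exo-trig attack of the aryl anion on the amide carbonyl. No stereocentre is formed: C2 and C3 come unchanged from 12 because neither the C2–O bond nor the C3–H bond is touched, and the trans arrangement they carry is also the more stable one. The step needs regioselective addition to an unsymmetrical aryne, secured by the inductive effect of the methoxy group beside the aryne (the group that becomes the C5 oxygen), and it needs acylation to outrun protonation of the aryl anion and retro-aldol cleavage of 20, for which the aprotic medium, the six-membered closure and the poor leaving-group ability of an amide enolate are relied on. Holding C4 as a tetrahedral adduct until the quench should also shield C3 from epimerisation and ring C from base-induced opening.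

Step 10
Reactants: 23 (2R,3R)-2-[2,5-bis(benzyloxy)-4-methoxyphenyl]-3,5,6,7-tetramethoxy-2,3-dihydro-4H-chromen-4-one
Product: 25 (2R,3R)-2-(2,5-dihydroxy-4-methoxyphenyl)-5-hydroxy-3,6,7-trimethoxy-2,3-dihydro-4H-chromen-4-one, via tris(dichloroboryl) ether 24 (not isolated)
Conditions: BCl3, C6HMe5, CH2Cl2, −78 to 0 °C; then H2O, under argon
Reagents that add atoms: none
Why: BCl3 with pentamethylbenzene as benzyl cation scavenger cleaves aryl benzyl ethers at low temperature, and BCl3 chelated between the C4 carbonyl and the C5 oxygen cleaves only the peri methyl ether, so the other aryl methyl ethers, the aliphatic C3 methyl ether and both stereocentres should survive.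

**Compound list**

1 | 2-methoxybenzene-1,4-diol | COc1cc(O)ccc1O | starting material
2 | 1,4-bis(benzyloxy)-2-methoxybenzene | COc1cc(OCc2ccccc2)ccc1OCc1ccccc1 | intermediate
3 | [2,5-bis(benzyloxy)-4-methoxybenzylidene]dimethyliminium chloride | COc1cc(OCc2ccccc2)c(C=[N+](C)C)cc1OCc1ccccc1.[Cl-] | intermediate
4 | 2,5-bis(benzyloxy)-4-methoxybenzaldehyde | COc1cc(OCc2ccccc2)c(C=O)cc1OCc1ccccc1 | intermediate
5 | (S)-4-benzyl-1,3-oxazolidine-2-thione | S=C1N[C@@H](Cc2ccccc2)CO1 | starting material
6 | methoxyacetyl chloride | COCC(Cl)=O | starting material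
7 | (S)-4-benzyl-3-(methoxyacetyl)-1,3-oxazolidine-2-thione | COCC(=O)N1[C@@H](Cc2ccccc2)COC1=S | intermediate
8 | trichlorotitanium (Z)-enolate of 7 | CO/C=C(\O[Ti](Cl)(Cl)Cl)N1[C@@H](Cc2ccccc2)COC1=S | intermediate
9 | trichlorotitanium aldolate of 10 | S=C1OC[C@H](Cc2ccccc2)N1C(=O)[C@H](OC)[C@H](O[Ti](Cl)(Cl)Cl)c1cc(OCc2ccccc2)c(OC)cc1OCc1ccccc1 | intermediate
10 | (4S)-4-benzyl-3-[(2R,3R)-3-[2,5-bis(benzyloxy)-4-methoxyphenyl]-3-hydroxy-2-methoxypropanoyl]-1,3-oxazolidine-2-thione | S=C1OC[C@H](Cc2ccccc2)N1C(=O)[C@H](OC)[C@H](O)c1cc(OCc2ccccc2)c(OC)cc1OCc1ccccc1 | intermediate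
11 | (2R,3R)-3-[2,5-bis(benzyloxy)-4-methoxyphenyl]-3-hydroxy-N,2-dimethoxy-N-methylpropanamide | CON(C)C(=O)[C@H](OC)[C@H](O)c1cc(OCc2ccccc2)c(OC)cc1OCc1ccccc1 | intermediate
12 | (2R,3R)-3-[2,5-bis(benzyloxy)-4-methoxyphenyl]-N,2-dimethoxy-N-methyl-3-[(trimethylsilyl)oxy]propanamide | CON(C)C(=O)[C@H](OC)[C@H](O[Si](C)(C)C)c1cc(OCc2ccccc2)c(OC)cc1OCc1ccccc1 | intermediate
13 | 3,4,5-trimethoxyphenol | COc1cc(O)cc(OC)c1OC | starting material
14 | 2-bromo-3,4,5-trimethoxyphenol | COc1cc(O)c(Br)c(OC)c1OC | intermediate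
15 | (2-bromo-3,4,5-trimethoxyphenoxy)trimethylsilane | COc1cc(O[Si](C)(C)C)c(Br)c(OC)c1OC | intermediate
16 | [2-lithio-3,4,5-trimethoxyphenoxy]trimethylsilane | COc1cc(O[Si](C)(C)C)c([Li])c(OC)c1OC | intermediate
17 | lithium 3,4,5-trimethoxy-2-(trimethylsilyl)phenolate | [Li+].[O-]c1cc(OC)c(OC)c(OC)c1[Si](C)(C)C | intermediate
18 | 3,4,5-trimethoxy-2-(trimethylsilyl)phenyl trifluoromethanesulfonate | COc1cc(OS(=O)(=O)C(F)(F)F)c([Si](C)(C)C)c(OC)c1OC | intermediate
19 | 3,4,5-trimethoxybenzyne (1,2-didehydro-3,4,5-trimethoxybenzene) | COC1=C(OC)C(OC)=CC#C1 | intermediate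
20 | potassium (1R,2R)-1-[2,5-bis(benzyloxy)-4-methoxyphenyl]-2-methoxy-3-[methoxy(methyl)amino]-3-oxopropan-1-olate | CON(C)C(=O)[C@H](OC)[C@H]([O-])c1cc(OCc2ccccc2)c(OC)cc1OCc1ccccc1.[K+] | intermediate
21 | potassium 2-{[(1R,2R)-1-[2,5-bis(benzyloxy)-4-methoxyphenyl]-2-methoxy-3-[methoxy(methyl)amino]-3-oxopropyl]oxy}-4,5,6-trimethoxybenzen-1-ide | CON(C)C(=O)[C@H](OC)[C@H](Oc1cc(OC)c(OC)c(OC)[c-]1)c1cc(OCc2ccccc2)c(OC)cc1OCc1ccccc1.[K+] | intermediate
22 | potassium (2R,3R)-2-[2,5-bis(benzyloxy)-4-methoxyphenyl]-3,5,6,7-tetramethoxy-4-[methoxy(methyl)amino]-3,4-dihydro-2H-chromen-4-olate (C4 undefined) | COc1cc(OCc2ccccc2)c([C@H]2Oc3cc(OC)c(OC)c(OC)c3C([O-])(N(C)OC)[C@@H]2OC)cc1OCc1ccccc1.[K+] | intermediate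
23 | (2R,3R)-2-[2,5-bis(benzyloxy)-4-methoxyphenyl]-3,5,6,7-tetramethoxy-2,3-dihydro-4H-chromen-4-one | COc1cc(OCc2ccccc2)c([C@H]2Oc3cc(OC)c(OC)c(OC)c3C(=O)[C@@H]2OC)cc1OCc1ccccc1 | intermediate
24 | (2R,3R)-5-[(dichloroboryl)oxy]-2-{2,5-bis[(dichloroboryl)oxy]-4-methoxyphenyl}-3,6,7-trimethoxy-2,3-dihydro-4H-chromen-4-one | COc1cc(OB(Cl)Cl)c([C@H]2Oc3cc(OC)c(OC)c(OB(Cl)Cl)c3C(=O)[C@@H]2OC)cc1OB(Cl)Cl | intermediate
25 | (2R,3R)-2-(2,5-dihydroxy-4-methoxyphenyl)-5-hydroxy-3,6,7-trimethoxy-2,3-dihydro-4H-chromen-4-one | COc1cc(O)c([C@H]2Oc3cc(OC)c(OC)c(O)c3C(=O)[C@@H]2OC)cc1O | target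

**Step count**

Total: 10 steps. Longest linear sequence: 7 steps (1, 2, 4, 5, 6, 9, 10).

**Steps most likely to fail**

Step 9 (proposed new method). The aryl anion may be protonated before it closes, leaving an open aryl ether; the alkoxide may fragment by retro-aldol; or desilylation may lag behind aryne formation so that the aryne is consumed unproductively. The fallback makes the two bonds one after the other by known chemistry; it sets out from 12 and comes back at 23. Commercial 5-fluoro-1,2,3-trimethoxybenzene is lithiated between fluorine and methoxy (n-BuLi, THF, −78 °C) to 2-fluoro-4,5,6-trimethoxyphenyllithium F1. This is acylated by Weinreb amide 12 at −78 °C to give (2R,3R)-3-[2,5-bis(benzyloxy)-4-methoxyphenyl]-1-(2-fluoro-4,5,6-trimethoxyphenyl)-2-methoxy-3-[(trimethylsilyl)oxy]propan-1-one F2 (bond C4–C4a). Fluoride (TBAF, THF, 0 °C to rt) then unmasks the alkoxide, which closes bond O1–C8a by intramolecular SNAr on the fluorine ortho to the ketone, with retention at C2, to give 23.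

Step 4. The anti/syn or facial selectivity may erode with this electron-rich, chelating aldehyde, and the ortho benzyl ether may be lost through chelation to TiCl4. The fallback replaces the stoichiometric titanium reaction by a magnesium-catalysed soft-enolisation aldol on an oxazolidinone; it sets out from 4 and comes back at 11. Commercial (S)-4-benzyl-1,3-oxazolidin-2-one is N-acylated with 6 (n-BuLi, THF, −78 °C) to (S)-4-benzyl-3-(methoxyacetyl)-1,3-oxazolidin-2-one F3. The anti-aldol with 4 (MgCl2 cat., Et3N, TMSCl, EtOAc, rt; then TFA, MeOH) should give, by the same chelated-enolate facial argument, (4S)-4-benzyl-3-[(2R,3R)-3-[2,5-bis(benzyloxy)-4-methoxyphenyl]-3-hydroxy-2-methoxypropanoyl]-1,3-oxazolidin-2-one F4. Transamination (Me3Al, MeNHOMe·HCl, CH2Cl2, 0 °C) converts F4 into 11.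

Step 10. The Lewis acid may over-demethylate (the C6 or C3 methyl ethers) or ionise the electron-rich benzylic C2–O1 bond, with epimerisation or trapping by the scavenger. The fallback places a benzyl group on the oxygen that becomes O5, so that the end game is hydrogenolysis only; it sets out from 12 and comes back at 25. Commercial 2-hydroxy-3,4-dimethoxybenzaldehyde is benzylated (BnBr, K2CO3, DMF) to 2-(benzyloxy)-3,4-dimethoxybenzaldehyde F5. Baeyer–Villiger oxidation and methanolysis (mCPBA, CH2Cl2; then K2CO3, MeOH) give 2-(benzyloxy)-3,4-dimethoxyphenol F6. Bromination ortho to the free hydroxyl (NBS, CH2Cl2, −78 °C) gives 2-(benzyloxy)-6-bromo-3,4-dimethoxyphenol F7. The sequence of step 8 gives 2-(benzyloxy)-3,4-dimethoxy-6-(trimethylsilyl)phenyl trifluoromethanesulfonate F8. Under the conditions of step 9 with 12, the aryne from F8, directed in the same way by its flanking benzyloxy group, should give (2R,3R)-5-(benzyloxy)-2-[2,5-bis(benzyloxy)-4-methoxyphenyl]-3,6,7-trimethoxy-2,3-dihydro-4H-chromen-4-one F9. Hydrogenolysis (H2, Pd/C (palladium on carbon), EtOAc, rt) removes the three benzyl groups and gives 25.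

**Further compounds**

F1 | step 9 | 2-fluoro-4,5,6-trimethoxyphenyllithium | COc1cc(F)c([Li])c(OC)c1OC
F2 | step 9 | (2R,3R)-3-[2,5-bis(benzyloxy)-4-methoxyphenyl]-1-(2-fluoro-4,5,6-trimethoxyphenyl)-2-methoxy-3-[(trimethylsilyl)oxy]propan-1-one | COc1cc(F)c(C(=O)[C@H](OC)[C@H](O[Si](C)(C)C)c2cc(OCc3ccccc3)c(OC)cc2OCc2ccccc2)c(OC)c1OC
F3 | step 4 | (S)-4-benzyl-3-(methoxyacetyl)-1,3-oxazolidin-2-one | COCC(=O)N1[C@@H](Cc2ccccc2)COC1=O
F4 | step 4 | (4S)-4-benzyl-3-[(2R,3R)-3-[2,5-bis(benzyloxy)-4-methoxyphenyl]-3-hydroxy-2-methoxypropanoyl]-1,3-oxazolidin-2-one | O=C1OC[C@H](Cc2ccccc2)N1C(=O)[C@H](OC)[C@H](O)c1cc(OCc2ccccc2)c(OC)cc1OCc1ccccc1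
F5 | step 10 | 2-(benzyloxy)-3,4-dimethoxybenzaldehyde | COc1ccc(C=O)c(OCc2ccccc2)c1OC
F6 | step 10 | 2-(benzyloxy)-3,4-dimethoxyphenol | COc1ccc(O)c(OCc2ccccc2)c1OC
F7 | step 10 | 2-(benzyloxy)-6-bromo-3,4-dimethoxyphenol | COc1cc(Br)c(O)c(OCc2ccccc2)c1OC
F8 | step 10 | 2-(benzyloxy)-3,4-dimethoxy-6-(trimethylsilyl)phenyl trifluoromethanesulfonate | COc1cc([Si](C)(C)C)c(OS(=O)(=O)C(F)(F)F)c(OCc2ccccc2)c1OC
F9 | step 10 | (2R,3R)-5-(benzyloxy)-2-[2,5-bis(benzyloxy)-4-methoxyphenyl]-3,6,7-trimethoxy-2,3-dihydro-4H-chromen-4-one | COc1cc(OCc2ccccc2)c([C@H]2Oc3cc(OC)c(OC)c(OCc4ccccc4)c3C(=O)[C@@H]2OC)cc1OCc1ccccc1
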